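**Plan**

1. Numbering: C1 quaternary methyl carbon, C2 ketone, C3, C4 (isopropyl CH), C5 (carbinol carbon), then C6, C7, C8 (methyl, alkene), C9, C10 (ester carbon, bonded to C1); α is the face of the C1 methyl group, β the other face.
2. Feature and cuts: the seven-membered ring C1/C5–C10, with its C8 methyl opposite C5, is a p-tolyl ring that has taken up one carbon, C1, next to the C2 ketone. C1–C5 and C1–C10 are therefore cut together (carbene carbon plus arene), after the C10 ester, the C4–isopropyl bond and the C5/C10 oxygens have been removed.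
3. Forward: a p-tolyl-tethered α-diazo ethyl ketone closes the cyclopentanone (C1–C5) and, by ring expansion of the arene, the seven-membered ring (C1–C10) in one step. The triene is then differentiated by C5=C6 epoxidation, Pd-mediated 1,6-opening to C10 and diimide reduction of C6=C7; the ester and the isopropyl group come last.
4. Stereochemistry: a C4 silyloxy stereocentre (asymmetric hydrogenation) sets C1 trans to itself in the key step, sends the epoxide oxygen to the α face (C5) and is then eliminated. C10 comes from the Pd opening (α) followed by Mitsunobu inversion (β). Isopropyl is delivered to C4 by the C5 alkoxide, cis to hydroxyl and methyl.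
5. An isopropyl group carried through the cyclisation would be expected to end trans to the C1 methyl group (a benzylic substituent turns away from the angular methyl), the opposite of the target; hence the silyloxy group at C4 and the late isopropyl addition.

Key step: step 5

Remarks: Diazoethane (5) is prepared immediately before use from commercial N-ethyl-N-nitrosourea and aqueous KOH and is counted as a starting material. Bicyclic intermediates are named with azulene locants (1 = C2, 3 = C4, 3a = C5, 8 = C10, 8a = C1) and the α/β convention above; absolute configurations are those of the SMILES strings.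

Step 1
Reactants: 1 ethyl 3-(4-methylphenyl)-3-oxopropanoate
Product: 2 ethyl (3R)-3-hydroxy-3-(4-methylphenyl)propanoate
Conditions: RuCl2[(S)-BINAP](dmf)n (0.5 mol %), H2 (50 bar), EtOH, 60 °C
Reagents that add atoms: none
Why: Noyori asymmetric hydrogenation of a β-keto ester through the ester-chelated ruthenium hydride; the (S)-diphosphine is expected to give the (R)-benzylic carbinol (the aryl group reverses the CIP label relative to the acetoacetate case; the antipodal ligand is available should the sense be opposite), and this is the only stereocentre carried into the key step.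

Step 2
Reactants: 2 ethyl (3R)-3-hydroxy-3-(4-methylphenyl)propanoate
Product: 3 ethyl (3R)-3-(4-methylphenyl)-3-[(triisopropylsilyl)oxy]propanoate
Conditions: TIPSOTf, 2,6-lutidine, CH2Cl2, 0 °C to rt
Reagents that add atoms: triisopropylsilyl trifluoromethanesulfonate, CC(C)[Si](C(C)C)(C(C)C)OS(=O)(=O)C(F)(F)F
Why: O-silylation of a secondary benzylic alcohol with a silyl triflate and a hindered base; the bulky, weakly Lewis-basic TIPS ether is chosen because it must later resist the rhodium carbenoid, shield one face of the ring and finally act as a leaving group.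

Step 3
Reactants: 3 ethyl (3R)-3-(4-methylphenyl)-3-[(triisopropylsilyl)oxy]propanoate
Product: 4 (3R)-3-(4-methylphenyl)-3-[(triisopropylsilyl)oxy]propanoic acid
Conditions: LiOH·H2O, THF/H2O, rt; then 1 M HCl to pH 3 at 0 °C
Reagents that add atoms: lithium hydroxide, [Li+].[OH-]
Why: saponification by acyl substitution; hydroxide hydrolyses the ester far faster than it enolises it, so the β-silyloxy group should not be eliminated and the stereocentre is untouched.

Step 4
Reactants: 4 (3R)-3-(4-methylphenyl)-3-[(triisopropylsilyl)oxy]propanoic acid; 5 diazoethane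
Product: 7 (5R)-2-diazo-5-(4-methylphenyl)-5-[(triisopropylsilyl)oxy]pentan-3-one, via isobutyl carbonic mixed anhydride 6 (not isolated)
Conditions: i-BuOCOCl, N-methylmorpholine, THF, −20 °C; then CH3CHN2 (Et2O), −20 to 0 °C
Reagents that add atoms: diazoethane (5), CC=[N+]=[N-]
Why: C-acylation of a diazoalkane by a mixed carbonic anhydride (the diazoethane form of the Arndt–Eistert diazoketone synthesis) puts the diazo group unambiguously on the carbon that becomes C1, without HCl and without the regiochemical and β-elimination problems of diazo transfer to the ethyl ketone.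

Step 5
Reactants: 7 (5R)-2-diazo-5-(4-methylphenyl)-5-[(triisopropylsilyl)oxy]pentan-3-one
Product: 9 (3R,8aR)-6,8a-dimethyl-3-[(triisopropylsilyl)oxy]-3,8a-dihydroazulen-1(2H)-one, via norcaradiene 8 (not isolated)
Conditions: Rh2(OAc)4 (1 mol %), CH2Cl2, 40 °C, slow addition of 7
Reagents that add atoms: none
Why: Rh2(OAc)4 expels N2 from 7 to give the rhodium carbenoid at C1, which adds to the ipso/ortho bond (C5/C10) of the p-tolyl ring to form norcaradiene 8; disrotatory 6π electrocyclic opening of the C5–C10 bond then gives cycloheptatriene 9, so that C1–C5 and C1–C10 are both made here. The closest known reaction type is the intramolecular Buchner reaction of 1-aryl-4-diazoalkan-3-ones to 8a-methyl-3,8a-dihydroazulen-1(2H)-ones. The cyclopentanone closes by carbene addition across the three-atom tether C2–C3–C4 (5-exo attack on the ipso carbon), and the seven-membered ring arises not by cyclisation but by ring expansion of the benzene ring (cyclopropanation, then electrocyclic opening). The new stereocentre C1 is controlled by C4: allylic 1,3-strain keeps the benzylic hydrogen in the arene plane next to the ortho C–H, the silyloxy group points to the arene face away from the carbenoid, and the C1 methyl group, which must sit endo over the ring, should therefore end trans to the silyloxy group. The step needs arene addition to win over 1,2-hydride shift of the α-methyl carbenoid, oxonium ylide formation and C–H insertion; slow addition, the five-membered tether geometry and the bulky, weakly basic TIPS ether are meant to secure this, and the two ortho carbons are equivalent so no regiochemical question arises.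

Step 6
Reactants: 9 (3R,8aR)-6,8a-dimethyl-3-[(triisopropylsilyl)oxy]-3,8a-dihydroazulen-1(2H)-one
Product: 10 3aα,4α-epoxy-6,8a-dimethyl-3β-[(triisopropylsilyl)oxy]-3,3a,4,8a-tetrahydroazulen-1(2H)-one
Conditions: DMDO (acetone, 1.05 equiv), CH2Cl2, −40 °C; concentrated cold and used at once
Reagents that add atoms: dimethyldioxirane, CC1(C)OO1
Why: neutral dioxirane epoxidation of the more substituted terminal double bond of the triene (C5=C6; the central C7=C8 bond would lose conjugation on both sides and C9=C10 is only disubstituted), with oxygen expected anti to the bulky allylic silyloxy group on C4, that is on the α face, which sets C5.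

Step 7
Reactants: 10 3aα,4α-epoxy-6,8a-dimethyl-3β-[(triisopropylsilyl)oxy]-3,3a,4,8a-tetrahydroazulen-1(2H)-one
Product: 11 3aα-hydroxy-6,8a-dimethyl-1-oxo-3β-[(triisopropylsilyl)oxy]-1,2,3,3a,8,8a-hexahydroazulen-8α-yl acetate
Conditions: Pd(PPh3)4 (5 mol %), AcOH (1.2 equiv), THF, 0 °C
Reagents that add atoms: acetic acid, CC(=O)O
Why: Tsuji–Trost opening of an alkenyl epoxide by a carboxylic acid in its vinylogous form: Pd(0) ionises the C6–O bond from the β face to a pentadienyl palladium alkoxide, and acetate adds anti to palladium at the terminus remote from the alkoxide (C10), so the C10 oxygen should end α, cis to the C5 hydroxyl, with the conjugated C6=C7/C8=C9 diene; acetate is used because the final ester has to be introduced with inversion.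

Step 8
Reactants: 11 3aα-hydroxy-6,8a-dimethyl-1-oxo-3β-[(triisopropylsilyl)oxy]-1,2,3,3a,8,8a-hexahydroazulen-8α-yl acetate
Product: 12 3aα-hydroxy-6,8a-dimethyl-1-oxo-3β-[(triisopropylsilyl)oxy]-1,2,3,3a,4,5,8,8a-octahydroazulen-8α-yl acetate
Conditions: 2-nitrobenzenesulfonylhydrazide, Et3N, CH2Cl2, rt
Reagents that add atoms: none
Why: diimide reduction (concerted syn transfer of H2) is very sensitive to alkene substitution, so the cis-disubstituted C6=C7 bond should be reduced before the trisubstituted C8=C9 bond, while ketone, acetate and silyl ether are inert; no stereocentre is formed.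

Step 9
Reactants: 12 3aα-hydroxy-6,8a-dimethyl-1-oxo-3β-[(triisopropylsilyl)oxy]-1,2,3,3a,4,5,8,8a-octahydroazulen-8α-yl acetate
Product: 14 3aα,8α-dihydroxy-6,8a-dimethyl-3a,4,5,8-tetrahydroazulen-1(8aH)-one, via enone acetate 13 (not isolated)
Conditions: LiOH·H2O, THF/H2O, 0 °C to rt
Reagents that add atoms: none
Why: E1cB β-elimination of silanolate from the β-silyloxy cyclopentanone (C3 is the only enolisable position) unveils the C3=C4 enone and removes the spent C4 stereocentre, and the same base then saponifies the hindered allylic acetate; C5 bears no hydrogen, so the γ-hydroxy enone cannot isomerise.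

Step 10
Reactants: 14 3aα,8α-dihydroxy-6,8a-dimethyl-3a,4,5,8-tetrahydroazulen-1(8aH)-one; 15 4-methoxybenzoic acid
Product: 16 3aα-hydroxy-6,8a-dimethyl-1-oxo-1,3a,4,5,8,8a-hexahydroazulen-8β-yl 4-methoxybenzoate
Conditions: PPh3, DIAD, THF, 0 °C to rt
Reagents that add atoms: 4-methoxybenzoic acid (15), COc1ccc(cc1)C(=O)O
Why: Mitsunobu esterification: only the secondary allylic C10 alcohol is activated (the tertiary C5 alcohol is not), and SN2 displacement by the carboxylate inverts C10 from α to β, giving the trans relationship to the C1 methyl and C5 hydroxyl groups required by the target.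

Step 11
Reactants: 16 3aα-hydroxy-6,8a-dimethyl-1-oxo-1,3a,4,5,8,8a-hexahydroazulen-8β-yl 4-methoxybenzoate; 17 isopropylmagnesium chloride
Product: 19 [(3R,3aS,8R,8aR)-3a-hydroxy-6,8a-dimethyl-1-oxo-3-(propan-2-yl)-1,2,3,3a,4,5,8,8a-octahydroazulen-8-yl] 4-methoxybenzoate (target CNP0246512.1), via magnesium enolate 18 (not isolated)
Conditions: i-PrMgCl (3.5 equiv), THF, −78 to −30 °C; then aq. NH4Cl
Reagents that add atoms: isopropylmagnesium chloride (17), CC(C)[Mg]Cl
Why: alkoxide-directed (ligand-assisted) conjugate addition of a Grignard reagent to a γ-oxido enone: the C5 magnesium alkoxide binds a second equivalent of reagent and delivers isopropyl to C4 on its own α face, which is also the convex face of the cis-fused bicycle and the face away from the C10 ester, so C4 should be set cis to the C5 hydroxyl and C1 methyl groups, the aryl ester surviving i-PrMgCl at this temperature.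

**Compound list**

1 | ethyl 3-(4-methylphenyl)-3-oxopropanoate | CCOC(=O)CC(=O)c1ccc(C)cc1 | starting material
2 | ethyl (3R)-3-hydroxy-3-(4-methylphenyl)propanoate | CCOC(=O)C[C@@H](O)c1ccc(C)cc1 | intermediate
3 | ethyl (3R)-3-(4-methylphenyl)-3-[(triisopropylsilyl)oxy]propanoate | CCOC(=O)C[C@@H](O[Si](C(C)C)(C(C)C)C(C)C)c1ccc(C)cc1 | intermediate
4 | (3R)-3-(4-methylphenyl)-3-[(triisopropylsilyl)oxy]propanoic acid | OC(=O)C[C@@H](O[Si](C(C)C)(C(C)C)C(C)C)c1ccc(C)cc1 | intermediate
5 | diazoethane | CC=[N+]=[N-] | starting material
6 | isobutyl carbonic mixed anhydride of 4 (not isolated) | CC(C)COC(=O)OC(=O)C[C@@H](O[Si](C(C)C)(C(C)C)C(C)C)c1ccc(C)cc1 | intermediate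
7 | (5R)-2-diazo-5-(4-methylphenyl)-5-[(triisopropylsilyl)oxy]pentan-3-one | CC(=[N+]=[N-])C(=O)C[C@@H](O[Si](C(C)C)(C(C)C)C(C)C)c1ccc(C)cc1 | intermediate
8 | norcaradiene valence isomer of 9 (cyclopropane C1–C5–C10, diene C6=C7/C8=C9, methyl endo; not isolated) | O=C1C[C@@H](O[Si](C(C)C)(C(C)C)C(C)C)[C@@]23C=CC(C)=C[C@@H]2[C@@]13C | intermediate
9 | (3R,8aR)-6,8a-dimethyl-3-[(triisopropylsilyl)oxy]-3,8a-dihydroazulen-1(2H)-one (silyloxy trans to the 8a-methyl group) | O=C1C[C@@H](O[Si](C(C)C)(C(C)C)C(C)C)C2=CC=C(C)C=C[C@@]12C | intermediate
10 | 3aα,4α-epoxy-6,8a-dimethyl-3β-[(triisopropylsilyl)oxy]-3,3a,4,8a-tetrahydroazulen-1(2H)-one | O=C1C[C@@H](O[Si](C(C)C)(C(C)C)C(C)C)[C@@]23O[C@@H]2C=C(C)C=C[C@@]13C | intermediate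
11 | 3aα-hydroxy-6,8a-dimethyl-1-oxo-3β-[(triisopropylsilyl)oxy]-1,2,3,3a,8,8a-hexahydroazulen-8α-yl acetate | O=C1C[C@@H](O[Si](C(C)C)(C(C)C)C(C)C)[C@@]2(O)C=CC(C)=C[C@H](OC(C)=O)[C@@]12C | intermediate
12 | 3aα-hydroxy-6,8a-dimethyl-1-oxo-3β-[(triisopropylsilyl)oxy]-1,2,3,3a,4,5,8,8a-octahydroazulen-8α-yl acetate | O=C1C[C@@H](O[Si](C(C)C)(C(C)C)C(C)C)[C@@]2(O)CCC(C)=C[C@H](OC(C)=O)[C@@]12C | intermediate
13 | 3aα-hydroxy-6,8a-dimethyl-1-oxo-1,3a,4,5,8,8a-hexahydroazulen-8α-yl acetate (not isolated) | O=C1C=C[C@@]2(O)CCC(C)=C[C@H](OC(C)=O)[C@@]12C | intermediate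
14 | 3aα,8α-dihydroxy-6,8a-dimethyl-3a,4,5,8-tetrahydroazulen-1(8aH)-one | O=C1C=C[C@@]2(O)CCC(C)=C[C@H](O)[C@@]12C | intermediate
15 | 4-methoxybenzoic acid | COc1ccc(cc1)C(=O)O | starting material
16 | 3aα-hydroxy-6,8a-dimethyl-1-oxo-1,3a,4,5,8,8a-hexahydroazulen-8β-yl 4-methoxybenzoate | O=C1C=C[C@@]2(O)CCC(C)=C[C@@H](OC(=O)c3ccc(OC)cc3)[C@@]12C | intermediate
17 | isopropylmagnesium chloride | CC(C)[Mg]Cl | starting material
18 | bis(chloromagnesium) enolate/alkoxide of 19 (not isolated) | Cl[Mg]OC1=C[C@H](C(C)C)[C@@]2(O[Mg]Cl)CCC(C)=C[C@@H](OC(=O)c3ccc(OC)cc3)[C@@]12C | intermediate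
19 | [(3R,3aS,8R,8aR)-3a-hydroxy-6,8a-dimethyl-1-oxo-3-(propan-2-yl)-1,2,3,3a,4,5,8,8a-octahydroazulen-8-yl] 4-methoxybenzoate | COc1ccc(C(=O)O[C@@H]2C=C(C)CC[C@]3(O)[C@@H](C(C)C)CC(=O)[C@]23C)cc1 | target

**Count and risks**

Total step count: 11. Longest linear sequence: 11 steps (from 1; compounds 5, 15 and 17 enter as purchased or freshly made reagents).

Steps most likely to fail:

Step 6 (epoxidation of the triene). The oxidant may fail to discriminate between the faces, because the axial C1 methyl group (α) and the C4 silyloxy group (β) shield opposite faces of C5=C6, or it may attack C7=C8; the dienyl epoxide may also rearrange before it is used. Fallback: give up substrate control for reagent control, that is a catalytic asymmetric (Shi) epoxidation with a fructose-derived ketone and Oxone in buffered MeCN/dimethoxymethane–water at 0 °C. The ketone enantiomer is chosen so that its spiro transition state places oxygen on the α face of the trisubstituted C5=C6 bond; this catalyst class also prefers trisubstituted over cis-disubstituted double bonds. The fallback sets out from 9 and returns to the route at 10; it makes no new compound (F0).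

Step 7 (palladium-mediated 1,6-opening). Acetate may attack the pentadienyl palladium complex at C6 or C8 instead of the hindered, neopentyl C10 terminus next to the α methyl group, or the complex may collapse by elimination. Fallback: a metal-free, protic opening that installs the final ester directly. Epoxide 10 is treated with 4-methoxybenzoic acid (15) and its tetrabutylammonium salt in CH2Cl2 at 0 °C; capture of the C6–C10 pentadienyl cation at its remote terminus, on the face away from the C1 methyl group, would give the 8β-(4-methoxybenzoate) dienyl silyl ether F1. Diimide, as in step 8, would give the C6–C7 saturated ester F2, and DBU in CH2Cl2 would eliminate the silanol to give 16. The fallback sets out from 10 and returns at 16; steps 9 and 10 are then not needed.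

Step 10 (Mitsunobu inversion). Substitution at the neopentyl, allylic C10 carbinol may be too slow, so that SN2′ delivery to C8 or elimination to a diene takes over. Fallback: oxidation and reduction in place of SN2 inversion, with the isopropyl group put in first. Diol 14 is taken through the Grignard addition of step 11 (one more equivalent for the second hydroxyl) to give the 3α-isopropyl 3aα,8α-diol ketone F3. MnO2 oxidises only the allylic C10 alcohol to the enedione F4. NaBH4/CeCl3 in MeOH at −78 °C (Luche reduction) should reduce the conjugated C10 carbonyl in preference to the saturated C2 ketone, with hydride entering from the convex α face, to give the 8β-alcohol F5. 4-Methoxybenzoyl chloride, DMAP and pyridine then acylate the secondary alcohol. The fallback sets out from 14 and returns at 19.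

Further compounds
F0 | step 6 | none | none
F1 | step 7 | 3aα-hydroxy-6,8a-dimethyl-1-oxo-3β-[(triisopropylsilyl)oxy]-1,2,3,3a,8,8a-hexahydroazulen-8β-yl 4-methoxybenzoate | O=C1C[C@@H](O[Si](C(C)C)(C(C)C)C(C)C)[C@@]2(O)C=CC(C)=C[C@@H](OC(=O)c3ccc(OC)cc3)[C@@]12C
F2 | step 7 | 3aα-hydroxy-6,8a-dimethyl-1-oxo-3β-[(triisopropylsilyl)oxy]-1,2,3,3a,4,5,8,8a-octahydroazulen-8β-yl 4-methoxybenzoate | O=C1C[C@@H](O[Si](C(C)C)(C(C)C)C(C)C)[C@@]2(O)CCC(C)=C[C@@H](OC(=O)c3ccc(OC)cc3)[C@@]12C
F3 | step 10 | 3aα,8α-dihydroxy-6,8a-dimethyl-3α-(propan-2-yl)-3,3a,4,5,8,8a-hexahydroazulen-1(2H)-one | O=C1C[C@H](C(C)C)[C@@]2(O)CCC(C)=C[C@H](O)[C@@]12C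
F4 | step 10 | 3aα-hydroxy-6,8a-dimethyl-3α-(propan-2-yl)-3,3a,4,5-tetrahydroazulene-1,8(2H,8aH)-dione | O=C1C[C@H](C(C)C)[C@@]2(O)CCC(C)=CC(=O)[C@@]12C
F5 | step 10 | 3aα,8β-dihydroxy-6,8a-dimethyl-3α-(propan-2-yl)-3,3a,4,5,8,8a-hexahydroazulen-1(2H)-one | O=C1C[C@H](C(C)C)[C@@]2(O)CCC(C)=C[C@@H](O)[C@@]12C
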